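## Analysis of the target

Target 15 is a biflavonoid. A 3,5,7-trihydroxy-2-(4-hydroxyphenyl)chroman-4-one (benzo ring A, pyranone ring C, aryl ring B on C2) is joined twice to a kaempferol unit: by a C–C bond from C2 to flavonol C8 and by an ether bond from C3 to flavonol O7. Together with flavonol C7 these two links form a 2,3-dihydrofuran ring that is cis-fused to ring C and annulated to the benzo ring of the flavonol. The only stereocentres are C2 (R; it bears O1, ring B, flavonol C8 and C3) and C3 (S; it bears OH, O7, the C4 carbonyl and C2). Both are fully substituted and adjacent, and the five-membered ring ties them together, so the cis fusion fixes the relative configuration and only one absolute element has to be set. C3 is a hemiketal carbon next to a ketone and carries an aryloxy group that can leave; C2 is a doubly benzylic ether carbon that can ionise; the six phenols and the flavonol enol are easily oxidised, so the free polyphenol should appear only at the end. The difficulty is the pair of vicinal tetrasubstituted centres, one of them a quaternary carbon holding two electron-rich aryl groups of similar size, with no neighbouring C–H to steer by. The strategy rests on reading C2 and C3 as the two carbons of a flavone C2=C3 bond. In a 3-aryloxyflavone whose aryloxy group is ring A of a second flavone, O7 is already on C3, one oxygen atom brings the double bond to the oxidation level of 15, and flavonol C8, ortho to O7, lies at five-ring distance from C2. The same oxidant can turn the C3–H of the second flavone into the flavonol hydroxyl.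

## Retrosynthetic reasoning

15 to 14. The five O–benzyl bonds on the phenols are cut. Pentabenzyl ether 14 keeps the C3 hydroxyl and the flavonol 3-hydroxyl free, because both come out of the key step and neither interferes with a neutral hydrogenolysis. What is gained is that every oxidation-sensitive phenol stays masked until the last operation.

14 to 12. The C2–C8 bond is cut and the oxygen atoms of the C3 hydroxyl and of the flavonol 3-hydroxyl are removed. This leads to 12, a flat, achiral bis-flavone ether in which a 5,7,4'-tribenzylated 3-aryloxyflavone carries a 5,4'-dibenzylated flavone through its O7. The cut is made at C2–C8 and not at C3–O7 because the ether bond can be made early by ordinary phenol alkylation, whereas the hindered diaryl quaternary carbon is best formed intramolecularly in a five-membered closure. Forward, an asymmetric double epoxidation gives bis-epoxide 13; acid opening of the upper oxirane at C2 and arylation by C8 must then give 14 with both stereocentres, while the lower oxirane isomerises to the flavonol.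

12 to 11. One O–benzyl bond, on the 5-oxygen of the lower flavone, is cut. Carrying this hydroxyl free through the preceding steps means the lower unit needs no selective protection, since its 7-hydroxyl is distinguished by acidity alone. The forward step is a forced etherification of a chelated phenol at a stage where no base-sensitive group is left.

11 to 9. The upper pyranone is opened at O1–C2 and at C2–C3. This gives α-aryloxy ketone 9, in which the 4-benzyloxybenzoyl group sits as an ester on the oxygen that becomes O1. Forward, a Baker–Venkataraman acyl transfer forms C2–C3 (diketone 10) and cyclodehydration forms O1–C2. The disconnection is chosen because it keeps the C3–O7 ether intact and uses the classical route to 3-alkoxyflavones.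

9 to 6 and 8. The CH2–O7 bond is cut, giving α-bromo ketone 6 and 4'-O-benzylapigenin 8. The ester in 6 is essential: with a free ortho hydroxyl the bromo ketone would close to a benzofuran-3-one under the basic alkylation conditions. The same ester is the aroyl donor for the following rearrangement, so it costs no extra step.

6 to 4, 2, 3 and 1. The C–Br bond is removed (ketone 4), then the ester C–O bond (phenol 2 and acid chloride 3), then two O–benzyl bonds (2,4,6-trihydroxyacetophenone 1). The bromination must hit the acetyl carbon and not the very electron-rich ring, which is why it is routed through enol silane 5.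

8 to 1 and 3. The lower pyranone is cut at O1–C2 and C2–C3, giving the same two building blocks 1 and 3 through diketone 7. The two hydroxyls of ring A need no protection because the polyanion of 1 is acylated on carbon.

## Alternatives that were turned down

Alternative 1: Ring C would be removed through O1–C2 and C4–C4a. Phenol A1 (3,5-bis(benzyloxy)phenol) would condense through an ortho carbon with aldehyde A2, a furo[2,3-h]-fused tribenzyl flavonol that already contains the C2–C8 and C3–O7 links as a 3-aryl-furan-2-carbaldehyde. The resulting ortho-quinone methide would close by oxa-6π electrocyclisation onto the aryl-bearing furan carbon to give 2H-chromene A3.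
- In its favour: it is convergent, no oxidant is used in the key step, and the C8-versus-C6 question is settled inside A2 before the key step. On that last point it is stronger than the chosen route, which relies on a selective arylation.
- Against it: the ring closure has to break furan aromaticity while forming a diaryl quaternary carbon, so the equilibrium may stay on the open side. A1 can also react at its para carbon. The absolute configuration would have to come from a chiral acid or counter-ion acting on a pericyclic step with no obvious handle. A3 still lacks the C3 hydroxyl and the C4 carbonyl, so at least two further oxidation steps on an acid-labile enol ether follow, and A2 needs a multi-step furan annulation.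
- Comparison: the chosen route reaches the final oxidation level in the bond-forming step and starts from a precursor made by textbook flavone chemistry.

Alternative 2: O1–C2 and C3–O7 would be cut with C2–C8 left in place. The substrate is para-quinone methide A4, whose exocyclic carbon carries flavonol C8 and a 1,2-diketone ending in the 2,6-dihydroxy-4-benzyloxyphenyl ring. A chiral phosphoric acid would guide one ring-A phenol onto the exocyclic carbon (1,6-addition, ring C), and the flavonol 7-hydroxyl would then add to the C3 ketone to give A5.
- In its favour: acid-catalysed enantioselective 1,6-additions to para-quinone methides are an established class, so the enantio-determining event has firmer precedent than the chiral oxidation chosen here. The hemiketal closes under thermodynamic control, and the C8 regiochemistry is fixed in advance.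
- Against it: A4 is fully substituted at the exocyclic carbon and conjugated to a vicinal dicarbonyl, so it is extremely electrophilic and likely to cyclise without the catalyst, hydrate or tautomerise. The catalyst would have to distinguish two faces defined by two large flat groups. Assembling A4 needs C8-acylation of a protected flavonol with a tricarbonyl chain, a late oxidation to the quinone methide, and a differentiated pattern of four benzyl ethers and three free phenols.
- Comparison: it is several steps longer, whereas the chosen route uses uniform benzyl protection and seven routine steps to 12.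

Alternative 3: C3–O7 would be cut last, after C2 has been set under the influence of a p-tolyl sulfoxide on C3. Pummerer activation of sulfoxide A6 with a silyl triflate and an amine base would give a thionium ion that the flavonol O7 captures, producing O,S-ketal A7.
- In its favour: Pummerer closures by oxygen nucleophiles are dependable, the cis fusion is automatic, and an enantiopure sulfoxide gives a predictable absolute configuration. On predictability it is stronger than the chosen route.
- Against it: A6 requires conjugate arylation at the already aryl-substituted C2 of a 3-sulfinylflavone, which is attack on a fully substituted, electron-rich β-carbon. The adduct can reopen by β-elimination of the ring-A phenoxide. The auxiliary is stoichiometric. A7 has sulfur where oxygen is needed, so a thiophile-mediated exchange in the presence of the flavonol is an extra step, and O7 has to be the only free hydroxyl among seven oxygens.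
- Comparison: the chosen route puts the oxygen on C3 directly and needs no auxiliary, at the price of a less certain sense and level of induction.

Key step: step 8

Assumption: the facial preference of the fructose-derived dioxirane on this tetrasubstituted olefin is extrapolated from its spiro transition-state model with ring oxygen O1 in the place normally taken by the olefinic hydrogen; this points to the L-fructose-derived ketone (obtainable from L-sorbose) for the (2R,3S) series, and the D-ketone would be substituted if the opposite sense were found.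

## Route

Step 1
Reactants: 1 2,4,6-trihydroxyacetophenone
Product: 2 1-[2,4-bis(benzyloxy)-6-hydroxyphenyl]ethan-1-one
Conditions: BnBr (2.05 equiv), K2CO3, DMF, 0 °C to rt
Reagents that add atoms: benzyl bromide, BrCc1ccccc1
Why: Williamson etherification; the para hydroxyl and one ortho hydroxyl are alkylated, while the remaining ortho hydroxyl is hydrogen-bonded to the ketone and should stay free for the ester of step 2.

Step 2
Reactants: 2 1-[2,4-bis(benzyloxy)-6-hydroxyphenyl]ethan-1-one; 3 4-(benzyloxy)benzoyl chloride
Product: 4 2-acetyl-3,5-bis(benzyloxy)phenyl 4-(benzyloxy)benzoate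
Conditions: pyridine, DMAP (cat.), CH2Cl2, 0 °C to rt
Reagents that add atoms: none
Why: DMAP-catalysed esterification of a chelated phenol, the standard entry to Baker–Venkataraman substrates; the ester also masks the ortho oxygen so that the later bromo ketone cannot close to a benzofuran-3-one.

Step 3
Reactants: 4 2-acetyl-3,5-bis(benzyloxy)phenyl 4-(benzyloxy)benzoate
Product: 6 3,5-bis(benzyloxy)-2-(bromoacetyl)phenyl 4-(benzyloxy)benzoate, via trimethylsilyl enol ether 5 (not isolated)
Conditions: Me3SiOTf, Et3N, CH2Cl2, 0 °C; then NBS, −20 to 0 °C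
Reagents that add atoms: N-bromosuccinimide, O=C1CCC(=O)N1Br
Why: α-Bromination of a ketone through its enol silane; soft enolisation leaves the aryl ester alone, and the enol silane should react with NBS far faster than the alkoxy-rich ring, so bromine goes to the acetyl carbon only.

Step 4
Reactants: 1 2,4,6-trihydroxyacetophenone; 3 4-(benzyloxy)benzoyl chloride
Product: 8 2-[4-(benzyloxy)phenyl]-5,7-dihydroxy-4H-chromen-4-one (4'-O-benzylapigenin), via 1,3-diketone 7 (not isolated)
Conditions: LiN(SiMe3)2 (4.2 equiv), THF, −78 °C to rt; aq. HCl; then AcOH, H2SO4 (cat.), 95 °C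
Reagents that add atoms: none
Why: C-acylation of the lithium polyanion of the acetophenone gives the 1,3-diketone directly and acid-catalysed cyclodehydration closes the pyranone, a known one-flask flavone synthesis for ring-A hydroxylated flavones.

Step 5
Reactants: 6 3,5-bis(benzyloxy)-2-(bromoacetyl)phenyl 4-(benzyloxy)benzoate; 8 2-[4-(benzyloxy)phenyl]-5,7-dihydroxy-4H-chromen-4-one
Product: 9 3,5-bis(benzyloxy)-2-[({2-[4-(benzyloxy)phenyl]-5-hydroxy-4-oxo-4H-chromen-7-yl}oxy)acetyl]phenyl 4-(benzyloxy)benzoate
Conditions: K2CO3 (1.2 equiv), acetone, rt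
Reagents that add atoms: none
Why: SN2 displacement of a phenacyl-type bromide by the 7-phenoxide (Williamson etherification); the 7-hydroxyl is by far the more acidic phenol, the 5-hydroxyl being held in a hydrogen bond to C4=O, and the mild heterogeneous base should not trigger acyl transfer at room temperature.

Step 6
Reactants: 9 3,5-bis(benzyloxy)-2-[({2-[4-(benzyloxy)phenyl]-5-hydroxy-4-oxo-4H-chromen-7-yl}oxy)acetyl]phenyl 4-(benzyloxy)benzoate
Product: 11 5,7-bis(benzyloxy)-2-[4-(benzyloxy)phenyl]-3-({2-[4-(benzyloxy)phenyl]-5-hydroxy-4-oxo-4H-chromen-7-yl}oxy)-4H-chromen-4-one, via 2-aryloxy-1,3-diketone 10 (not isolated)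
Conditions: LiN(SiMe3)2 (3.3 equiv), THF, −78 to −10 °C; AcOH; then AcOH, H2SO4 (cat.), 80 °C
Reagents that add atoms: none
Why: Baker–Venkataraman rearrangement, in which the enolate of the α-aryloxy ketone attacks the neighbouring aryl ester, followed by acid cyclodehydration of the liberated phenol onto the new aroyl ketone, as in the classical route to 3-alkoxyflavones.

Step 7
Reactants: 11 5,7-bis(benzyloxy)-2-[4-(benzyloxy)phenyl]-3-({2-[4-(benzyloxy)phenyl]-5-hydroxy-4-oxo-4H-chromen-7-yl}oxy)-4H-chromen-4-one
Product: 12 5,7-bis(benzyloxy)-3-({5-(benzyloxy)-2-[4-(benzyloxy)phenyl]-4-oxo-4H-chromen-7-yl}oxy)-2-[4-(benzyloxy)phenyl]-4H-chromen-4-one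
Conditions: BnBr, K2CO3, Bu4NI (cat.), DMF, 60 °C
Reagents that add atoms: benzyl bromide, BrCc1ccccc1
Why: Williamson etherification of the chelated 5-hydroxyl, which needs heat but has no competitor left; the benzyl group removes an oxidisable phenol and biases the later arylation toward C8.

Step 8
Reactants: 12 5,7-bis(benzyloxy)-3-({5-(benzyloxy)-2-[4-(benzyloxy)phenyl]-4-oxo-4H-chromen-7-yl}oxy)-2-[4-(benzyloxy)phenyl]-4H-chromen-4-one
Product: 14 (2R,3S)-pentabenzyl ether of the target (C3 hydroxyl free; flavonol 3-hydroxyl free), via bis-epoxide 13 (not isolated)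
Conditions: 1,2:4,5-di-O-isopropylidene-β-L-erythro-2,3-hexodiulo-2,6-pyranose (1.0 equiv, in portions), KHSO5 (as 2KHSO5·KHSO4·K2SO4), K2CO3, Bu4NHSO4, MeCN–DMM–CH2Cl2/aq. Na2B4O7 buffer (pH 10.5), 0 °C; Na2S2O3, extraction; then CSA (0.2 equiv), 4 Å MS, CH2Cl2, −20 °C to rt
Reagents that add atoms: potassium peroxymonosulfate KHSO5, [K+].[O-]S(=O)(=O)OO (both new oxygen atoms, passed on by the chiral dioxirane)
Why: Proposed new method: the chiral dioxirane transfers oxygen through a spiro transition state to both chromone C2=C3 bonds; the closest known reactions are dimethyldioxirane epoxidation of flavones and 3-alkoxyflavones and ketone-catalysed asymmetric epoxidation of trisubstituted olefins and enol ethers, not yet shown on a tetrasubstituted chromone enol ether. Acid then ionises the upper oxirane at C2–O, because that cation is stabilised by O1 and the 4-benzyloxyphenyl group whereas a cation at C3 would sit next to the C4 carbonyl. Flavonol C8 adds to this oxocarbenium ion in a 5-exo-trig Friedel–Crafts closure, the ring-closure mode known from acid cyclisation of α-aryloxy ketones to benzofurans, forming C2–C8 and the dihydrofuran ring. The lower oxirane opens in the same way but can only lose the C3 proton and emerges as the 3-hydroxyflavone. C3 is set by the reagent: the L-ketone dioxirane is expected to deliver oxygen to the face that is Si at C2 and Re at C3, which leaves the hydroxyl where 15 has it. C2 is set by the substrate: the O7 tether reaches the cation only from the face opposite the former epoxide oxygen, so the fusion is cis and C2 becomes R. The step needs C8 over C6, which the 5-benzyloxy group should secure (C8 is para to this full-strength donor, C6 is crowded between it and O7), and it needs arylation to outrun loss of the aryloxy group from the C3 hemiketal, which is why the cyclisation stage is run water-free after the oxidant has been destroyed.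

Step 9
Reactants: 14 (2R,3S)-pentabenzyl ether of the target
Product: 15 CNP0314633.1
Conditions: H2 (1 atm), 10% Pd/C, THF–EtOAc, rt
Reagents that add atoms: none
Why: Catalytic hydrogenolysis of five aryl benzyl ethers; both stereocentres are fully substituted and the C3 ketal is locked cis by the C2–C8 bond, so neutral conditions should not scramble them.

## Compound list

1 | 2,4,6-trihydroxyacetophenone | CC(=O)c1c(O)cc(O)cc1O | starting material
2 | 1-[2,4-bis(benzyloxy)-6-hydroxyphenyl]ethan-1-one | CC(=O)c1c(O)cc(OCc2ccccc2)cc1OCc1ccccc1 | intermediate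
3 | 4-(benzyloxy)benzoyl chloride | O=C(Cl)c1ccc(OCc2ccccc2)cc1 | starting material
4 | 2-acetyl-3,5-bis(benzyloxy)phenyl 4-(benzyloxy)benzoate | CC(=O)c1c(OC(=O)c2ccc(OCc3ccccc3)cc2)cc(OCc2ccccc2)cc1OCc1ccccc1 | intermediate
5 | 3,5-bis(benzyloxy)-2-[1-(trimethylsilyloxy)ethenyl]phenyl 4-(benzyloxy)benzoate | C=C(O[Si](C)(C)C)c1c(OC(=O)c2ccc(OCc3ccccc3)cc2)cc(OCc2ccccc2)cc1OCc1ccccc1 | intermediate (not isolated)
6 | 3,5-bis(benzyloxy)-2-(bromoacetyl)phenyl 4-(benzyloxy)benzoate | O=C(CBr)c1c(OC(=O)c2ccc(OCc3ccccc3)cc2)cc(OCc2ccccc2)cc1OCc1ccccc1 | intermediate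
7 | 1-[4-(benzyloxy)phenyl]-3-(2,4,6-trihydroxyphenyl)propane-1,3-dione | O=C(CC(=O)c1c(O)cc(O)cc1O)c1ccc(OCc2ccccc2)cc1 | intermediate (not isolated)
8 | 2-[4-(benzyloxy)phenyl]-5,7-dihydroxy-4H-chromen-4-one (4'-O-benzylapigenin) | O=c1cc(-c2ccc(OCc3ccccc3)cc2)oc2cc(O)cc(O)c12 | intermediate
9 | 3,5-bis(benzyloxy)-2-[({2-[4-(benzyloxy)phenyl]-5-hydroxy-4-oxo-4H-chromen-7-yl}oxy)acetyl]phenyl 4-(benzyloxy)benzoate | O=C(COc1cc(O)c2c(=O)cc(-c3ccc(OCc4ccccc4)cc3)oc2c1)c1c(OC(=O)c2ccc(OCc3ccccc3)cc2)cc(OCc2ccccc2)cc1OCc1ccccc1 | intermediate
10 | 1-[2,4-bis(benzyloxy)-6-hydroxyphenyl]-3-[4-(benzyloxy)phenyl]-2-({2-[4-(benzyloxy)phenyl]-5-hydroxy-4-oxo-4H-chromen-7-yl}oxy)propane-1,3-dione (racemic at the central carbon, centre lost on cyclisation) | O=C(c1ccc(OCc2ccccc2)cc1)C(Oc1cc(O)c2c(=O)cc(-c3ccc(OCc4ccccc4)cc3)oc2c1)C(=O)c1c(O)cc(OCc2ccccc2)cc1OCc1ccccc1 | intermediate (not isolated)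
11 | 5,7-bis(benzyloxy)-2-[4-(benzyloxy)phenyl]-3-({2-[4-(benzyloxy)phenyl]-5-hydroxy-4-oxo-4H-chromen-7-yl}oxy)-4H-chromen-4-one | O=c1c(Oc2cc(O)c3c(=O)cc(-c4ccc(OCc5ccccc5)cc4)oc3c2)c(-c2ccc(OCc3ccccc3)cc2)oc2cc(OCc3ccccc3)cc(OCc3ccccc3)c12 | intermediate
12 | 5,7-bis(benzyloxy)-3-({5-(benzyloxy)-2-[4-(benzyloxy)phenyl]-4-oxo-4H-chromen-7-yl}oxy)-2-[4-(benzyloxy)phenyl]-4H-chromen-4-one (5,7,4'-tri-O-benzylkaempferol 3-(5,4'-di-O-benzylapigenin-7-yl) ether) | O=c1c(Oc2cc(OCc3ccccc3)c3c(=O)cc(-c4ccc(OCc5ccccc5)cc4)oc3c2)c(-c2ccc(OCc3ccccc3)cc2)oc2cc(OCc3ccccc3)cc(OCc3ccccc3)c12 | intermediate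
13 | bis-epoxide of 12: (2S,3S)-2,3-oxirane on the 3-aryloxy unit and (2R,3S)-2,3-oxirane on the lower unit (lower configuration as the model predicts, without consequence) | O=C1c2c(OCc3ccccc3)cc(OCc3ccccc3)cc2O[C@@]2(c3ccc(OCc4ccccc4)cc3)O[C@@]12Oc1cc(OCc2ccccc2)c2c(c1)O[C@@]1(c3ccc(OCc4ccccc4)cc3)O[C@H]1C2=O | intermediate (not isolated)
14 | (2R,3S)-5,7-bis(benzyloxy)-2-[4-(benzyloxy)phenyl]-3-hydroxychroman-4-one joined from C2 to C8 and from C3 to O7 of 5-(benzyloxy)-2-[4-(benzyloxy)phenyl]-3-hydroxy-4H-chromen-4-one (pentabenzyl ether of 15) | O=C1c2c(OCc3ccccc3)cc(OCc3ccccc3)cc2O[C@]2(c3ccc(OCc4ccccc4)cc3)c3c(cc(OCc4ccccc4)c4c(=O)c(O)c(-c5ccc(OCc6ccccc6)cc5)oc34)O[C@]12O | intermediate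
15 | (2R,3S)-3,5,7-trihydroxy-2-(4-hydroxyphenyl)chroman-4-one joined from C2 to C8 and from C3 to O7 of 3,5-dihydroxy-2-(4-hydroxyphenyl)-4H-chromen-4-one (CNP0314633.1) | O=C1c2c(O)cc(O)cc2O[C@]2(c3ccc(O)cc3)c3c(cc(O)c4c(=O)c(O)c(-c5ccc(O)cc5)oc34)O[C@]12O | target

## Step count and uncertain steps

Total: 9 steps. Longest linear sequence: 8 steps (1 to 2, 4, 6, 9, 11, 12, 14, 15; step 4 is a one-step side branch to 8).

Step 8 (key step, the one step that extends known chemistry). Three processes may fail.
- Oxygen transfer to an electron-poor tetrasubstituted enol ether may be slow, so Baeyer–Villiger loss of the ketone and unselective background oxidation by KHSO5 can erode conversion and facial selectivity.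
- The sense of induction rests on an extrapolated model.
- At pH 10 the upper oxirane may open with water and the C3 hemiketal may then expel the lower flavone as a phenoxide.

The fallback uses known chemistry and sets out from 12. Both double bonds are epoxidised with isolated dimethyldioxirane in acetone–CH2Cl2 at 0 °C to rt, which is neutral and water-free. Without a chiral reagent this gives 13 together with mirror-image bis-epoxide F1 and the two diastereomers, lower-inverted bis-epoxide F2 and upper-inverted bis-epoxide F3. The configuration of the lower oxirane is erased in the next operation, so after evaporation and treatment with CSA in CH2Cl2 the mixture should converge on racemic 14, that is 14 and mirror-image pentabenzyl ether F4. Preparative chromatography on a cellulose tris(3,5-dimethylphenylcarbamate) phase separates the two, and 14 rejoins the route at step 9.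

Step 6. The acyl transfer may stall or reverse by retro-Claisen cleavage, the amide base may add to C2 of the lower chromone, and the 2-substituted diketone may cyclise slowly. The fallback sets out from 9 and replaces acyl transfer by an aldehyde condensation. Methanolysis of the aryl ester (K2CO3, MeOH–THF, 0 °C) gives free ortho-hydroxy α-aryloxy ketone F5. Condensation with 4-(benzyloxy)benzaldehyde (piperidine, EtOH, reflux; aldol condensation then oxa-Michael closure) gives racemic trans-3-aryloxyflavanone F6. Dehydrogenation with I2 (cat.) in DMSO at 120 °C returns 11.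

Step 3. Bromination may occur on the alkoxy-rich ring instead of the enol silane carbon, or acyl migration may start under the amine base. The fallback sets out from 4 through enol silane 5 and avoids any halogen electrophile. Rubottom oxidation (mCPBA, NaHCO3, CH2Cl2, 0 °C) gives α-silyloxy ketone F7, which is desilylated on work-up (citric acid, MeOH) to α-hydroxy ketone F8. Mitsunobu etherification with 8 (PPh3, DIAD, THF, 0 °C) gives 9, so steps 3 and 5 are both replaced.

Step 9. Over-reduction is the concern: hydrogenolysis of the doubly benzylic C2–O1 bond or saturation of the flavonol double bond before the last benzyl ether is gone. The fallback sets out from 14 and removes the benzyl groups by Lewis-acid cleavage instead of hydrogen (BCl3, pentamethylbenzene as cation trap, CH2Cl2, −78 °C). This gives 15 directly and makes no new compound.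

## Further compounds

F1 | step 8 | mirror image of bis-epoxide 13 | O=C1c2c(OCc3ccccc3)cc(OCc3ccccc3)cc2O[C@]2(c3ccc(OCc4ccccc4)cc3)O[C@]12Oc1cc(OCc2ccccc2)c2c(c1)O[C@]1(c3ccc(OCc4ccccc4)cc3)O[C@@H]1C2=O
F2 | step 8 | diastereomer of 13 with the lower oxirane inverted | O=C1c2c(OCc3ccccc3)cc(OCc3ccccc3)cc2O[C@@]2(c3ccc(OCc4ccccc4)cc3)O[C@@]12Oc1cc(OCc2ccccc2)c2c(c1)O[C@]1(c3ccc(OCc4ccccc4)cc3)O[C@@H]1C2=O
F3 | step 8 | diastereomer of 13 with the upper oxirane inverted | O=C1c2c(OCc3ccccc3)cc(OCc3ccccc3)cc2O[C@]2(c3ccc(OCc4ccccc4)cc3)O[C@]12Oc1cc(OCc2ccccc2)c2c(c1)O[C@@]1(c3ccc(OCc4ccccc4)cc3)O[C@H]1C2=O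
F4 | step 8 | (2S,3R) mirror image of pentabenzyl ether 14 | O=C1c2c(OCc3ccccc3)cc(OCc3ccccc3)cc2O[C@@]2(c3ccc(OCc4ccccc4)cc3)c3c(cc(OCc4ccccc4)c4c(=O)c(O)c(-c5ccc(OCc6ccccc6)cc5)oc34)O[C@@]12O
F5 | step 6 | 1-[2,4-bis(benzyloxy)-6-hydroxyphenyl]-2-({2-[4-(benzyloxy)phenyl]-5-hydroxy-4-oxo-4H-chromen-7-yl}oxy)ethan-1-one | O=C(COc1cc(O)c2c(=O)cc(-c3ccc(OCc4ccccc4)cc3)oc2c1)c1c(O)cc(OCc2ccccc2)cc1OCc1ccccc1
F6 | step 6 | trans-5,7-bis(benzyloxy)-2-[4-(benzyloxy)phenyl]-3-({2-[4-(benzyloxy)phenyl]-5-hydroxy-4-oxo-4H-chromen-7-yl}oxy)chroman-4-one (racemic, one enantiomer drawn) | O=C1c2c(OCc3ccccc3)cc(OCc3ccccc3)cc2O[C@H](c2ccc(OCc3ccccc3)cc2)[C@H]1Oc1cc(O)c2c(=O)cc(-c3ccc(OCc4ccccc4)cc3)oc2c1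
F7 | step 3 | 3,5-bis(benzyloxy)-2-[(trimethylsilyloxy)acetyl]phenyl 4-(benzyloxy)benzoate | O=C(CO[Si](C)(C)C)c1c(OC(=O)c2ccc(OCc3ccccc3)cc2)cc(OCc2ccccc2)cc1OCc1ccccc1
F8 | step 3 | 3,5-bis(benzyloxy)-2-(hydroxyacetyl)phenyl 4-(benzyloxy)benzoate | O=C(CO)c1c(OC(=O)c2ccc(OCc3ccccc3)cc2)cc(OCc2ccccc2)cc1OCc1ccccc1
F0 | step 9 | none | none
A1 | alternative 1 | 3,5-bis(benzyloxy)phenol | Oc1cc(OCc2ccccc2)cc(OCc2ccccc2)c1
A2 | alternative 1 | 3,5-bis(benzyloxy)-2,9-bis[4-(benzyloxy)phenyl]-4-oxo-4H-furo[2,3-h]chromene-8-carbaldehyde | O=Cc1oc2cc(OCc3ccccc3)c3c(=O)c(OCc4ccccc4)c(-c4ccc(OCc5ccccc5)cc4)oc3c2c1-c1ccc(OCc2ccccc2)cc1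
A3 | alternative 1 | 2H-chromene hexabenzyl ether with the dihydrofuran ring in place and C3=C4 unsaturated | C1=C2Oc3cc(OCc6ccccc6)c4c(=O)c(OCc6ccccc6)c(-c5ccc(OCc6ccccc6)cc5)oc4c3[C@@]2(c2ccc(OCc6ccccc6)cc2)Oc2cc(OCc6ccccc6)cc(OCc6ccccc6)c12
A4 | alternative 2 | para-quinone methide bearing the flavonol C8 and the 1,2-diketone on its exocyclic carbon | O=C1C=CC(=C(c2c(O)cc(OCc3ccccc3)c3c(=O)c(OCc4ccccc4)c(-c4ccc(OCc5ccccc5)cc4)oc23)C(=O)C(=O)c2c(O)cc(OCc3ccccc3)cc2O)C=C1
A5 | alternative 2 | target tetrabenzyl ether with free ring-B and chromanone 5-hydroxyls | O=C1c2c(O)cc(OCc6ccccc6)cc2O[C@]2(c3ccc(O)cc3)c3c(cc(OCc6ccccc6)c4c(=O)c(OCc6ccccc6)c(-c5ccc(OCc6ccccc6)cc5)oc34)O[C@]12O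
A6 | alternative 3 | 2,2-diaryl-3-(p-tolylsulfinyl)chroman-4-one with free flavonol 7-hydroxyl (C2 as in the target; C3 and sulfur configurations left open) | O=C1c2c(OCc3ccccc3)cc(OCc3ccccc3)cc2O[C@](c2ccc(OCc3ccccc3)cc2)(c2c(O)cc(OCc3ccccc3)c3c(=O)c(OCc4ccccc4)c(-c4ccc(OCc5ccccc5)cc4)oc23)C1S(=O)c1ccc(C)cc1
A7 | alternative 3 | hexabenzyl target with p-tolylthio in place of the C3 hydroxyl | O=C1c2c(OCc6ccccc6)cc(OCc6ccccc6)cc2O[C@]2(c3ccc(OCc6ccccc6)cc3)c3c(cc(OCc6ccccc6)c4c(=O)c(OCc6ccccc6)c(-c5ccc(OCc6ccccc6)cc5)oc34)O[C@]12Sc1ccc(C)cc1
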